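**Retrosynthetic overview**
- Target 11 ⇐ bis-stilbene tris(benzyl ether) 10 by one H2/Pd–C operation, which saturates both bridges and frees all three OH groups.
- Key C–C disconnection: the ring C–CH=CH–ring D bond of 10 ⇐ aldehyde 7 + aldehyde 2. The formyl carbon of 2 is made nucleophilic as its N–H hydrazone 9 (a benzyl-carbanion equivalent under Ru catalysis), so two normally electrophilic carbonyl carbons are joined with loss of N2 and H2O.
- 7 ⇐ SNAr of phenol 5 on 4-fluorobenzaldehyde 6 (diaryl ether); 5 ⇐ Horner–Wadsworth–Emmons reaction of phosphonate 3 with aldehyde 4; 2 ⇐ bis-benzylation of 1.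
- No ring is constructed: all four benzene rings are bought and connected in the order A–B, then B–O–C, then C–D.

Assumption: the target has no stereocentre and no stereogenic double bond, so it is achiral and there is no enantiomer to select; 4-(benzyloxy)-3-hydroxybenzaldehyde is taken as a catalogue chemical.

**Route**

Step 1
Reactants: 1 2,5-dihydroxybenzaldehyde
Product: 2 2,5-bis(benzyloxy)benzaldehyde
Conditions: BnBr (2.4 equiv), K2CO3 (3 equiv), DMF, N2, 60 °C
Reagents that add atoms: benzyl bromide, BrCc1ccccc1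
Why: Williamson ether synthesis on both phenoxides (run under N2 because the hydroquinone is air-sensitive in base) installs benzyl groups that the final hydrogenolysis removes without touching the methyl ether.

Step 2
Reactants: 3 diethyl (3-methoxybenzyl)phosphonate; 4 4-(benzyloxy)-3-hydroxybenzaldehyde
Product: 5 2-(benzyloxy)-5-[(E)-2-(3-methoxyphenyl)ethenyl]phenol
Conditions: KOtBu (2.5 equiv), DMF, 0 °C → rt; 1 M HCl work-up
Reagents that add atoms: none
Why: Horner–Wadsworth–Emmons olefination with a benzylic phosphonate gives the E-stilbene; the extra equivalent of base holds the phenol as its phenoxide, which sits meta to the aldehyde and so leaves it reactive enough.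

Step 3
Reactants: 5 2-(benzyloxy)-5-[(E)-2-(3-methoxyphenyl)ethenyl]phenol; 6 4-fluorobenzaldehyde
Product: 7 4-{2-(benzyloxy)-5-[(E)-2-(3-methoxyphenyl)ethenyl]phenoxy}benzaldehyde
Conditions: K2CO3 (2 equiv), DMF, N2, 120 °C
Reagents that add atoms: none
Why: Nucleophilic aromatic substitution (SNAr) of the para-formyl-activated fluoride by the phenoxide forms the diaryl ether and leaves the aldehyde needed for the key coupling.

Step 4
Reactants: 2 2,5-bis(benzyloxy)benzaldehyde; 8 hydrazine monohydrate; 7 4-{2-(benzyloxy)-5-[(E)-2-(3-methoxyphenyl)ethenyl]phenoxy}benzaldehyde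
Product: 10 1,4-bis(benzyloxy)-2-[(E)-2-(4-{2-(benzyloxy)-5-[(E)-2-(3-methoxyphenyl)ethenyl]phenoxy}phenyl)ethenyl]benzene, via N–H hydrazone 9 (not isolated)
Conditions: 2 (1.3 equiv), N2H4·H2O (1.35 equiv), THF, rt, 1 h; then 7 (1.0 equiv), [Ru(p-cymene)Cl2]2 (1.5 mol%), dmpe (3 mol%), KOtBu (50 mol%), THF, N2, 50 °C, 16 h (loadings approximate, from memory of the published protocol)
Reagents that add atoms: none
Why: Ru(II)-catalysed hydrazone-mediated carbonyl reductive cross-coupling (Wolff–Kishner-type carbonyl umpolung olefination): Ru-bound, deprotonated hydrazone 9 adds through its carbon to the C=O of 7 in a six-membered transition state, and the resulting β-hydroxy diazene loses N2 and hydroxide (E1cB) to give the mainly E alkene, whose geometry does not matter because it is hydrogenated next.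

Step 5
Reactants: 10 1,4-bis(benzyloxy)-2-[(E)-2-(4-{2-(benzyloxy)-5-[(E)-2-(3-methoxyphenyl)ethenyl]phenoxy}phenyl)ethenyl]benzene
Product: 11 2-[2-(4-{2-hydroxy-5-[2-(3-methoxyphenyl)ethyl]phenoxy}phenyl)ethyl]benzene-1,4-diol
Conditions: H2 (1–3 bar), 10% Pd/C, EtOAc/MeOH 1:1, rt; filtration and concentration under N2
Reagents that add atoms: none
Why: Heterogeneous Pd-catalysed hydrogenation and hydrogenolysis saturates both stilbene C=C bonds and cleaves the three aryl benzyl ethers in one operation, while the aryl methyl ether and the diaryl ether are inert; no stereocentre is created.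

**Compound list**

1 | 2,5-dihydroxybenzaldehyde | O=Cc1cc(O)ccc1O | starting material
2 | 2,5-bis(benzyloxy)benzaldehyde | O=Cc1cc(OCc2ccccc2)ccc1OCc1ccccc1 | intermediate
3 | diethyl (3-methoxybenzyl)phosphonate | CCOP(=O)(OCC)Cc1cccc(OC)c1 | starting material
4 | 4-(benzyloxy)-3-hydroxybenzaldehyde | O=Cc1ccc(OCc2ccccc2)c(O)c1 | starting material
5 | 2-(benzyloxy)-5-[(E)-2-(3-methoxyphenyl)ethenyl]phenol | COc1cccc(/C=C/c2ccc(OCc3ccccc3)c(O)c2)c1 | intermediate
6 | 4-fluorobenzaldehyde | O=Cc1ccc(F)cc1 | starting material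
7 | 4-{2-(benzyloxy)-5-[(E)-2-(3-methoxyphenyl)ethenyl]phenoxy}benzaldehyde | COc1cccc(/C=C/c2ccc(OCc3ccccc3)c(Oc3ccc(C=O)cc3)c2)c1 | intermediate
8 | hydrazine monohydrate | NN.O | starting material
9 | (E)-[2,5-bis(benzyloxy)benzylidene]hydrazine (N–H hydrazone of 2, formed in the flask) | N/N=C/c1cc(OCc2ccccc2)ccc1OCc1ccccc1 | intermediate
10 | 1,4-bis(benzyloxy)-2-[(E)-2-(4-{2-(benzyloxy)-5-[(E)-2-(3-methoxyphenyl)ethenyl]phenoxy}phenyl)ethenyl]benzene | COc1cccc(/C=C/c2ccc(OCc3ccccc3)c(Oc3ccc(/C=C/c4cc(OCc5ccccc5)ccc4OCc4ccccc4)cc3)c2)c1 | intermediate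
11 | 2-[2-(4-{2-hydroxy-5-[2-(3-methoxyphenyl)ethyl]phenoxy}phenyl)ethyl]benzene-1,4-diol | COc1cccc(CCc2ccc(O)c(Oc3ccc(CCc4cc(O)ccc4O)cc3)c2)c1 | target

**Step count**

Total steps: 5. Longest linear sequence: 4 (steps 2, 3, 4, 5, from 3 and 4); step 1 is a one-step side branch.

**Steps most likely to fail, with fallbacks**

Step 4 (key coupling) is the riskiest. Both partners are electron-rich, the hydrazone carries an ortho benzyloxy group, and azine formation or Wolff–Kishner reduction of 9 can compete. The fallback sets out from 2 and 7 and comes back to the route at 11, using a stoichiometric acyl-anion equivalent instead of the catalytic hydrazone. Aldehyde 2 is converted with propane-1,3-dithiol and BF3·OEt2 (CH2Cl2, 0 °C) into 2-[2,5-bis(benzyloxy)phenyl]-1,3-dithiane F1. Aldehyde 7 is reduced with NaBH4 (MeOH/THF, 0 °C) to (4-{2-(benzyloxy)-5-[(E)-2-(3-methoxyphenyl)ethenyl]phenoxy}phenyl)methanol F2. F2 is brominated with CBr4/PPh3 (CH2Cl2, 0 °C) to 1-(benzyloxy)-2-[4-(bromomethyl)phenoxy]-4-[(E)-2-(3-methoxyphenyl)ethenyl]benzene F3. F1 is lithiated (n-BuLi, THF, −78 → −30 °C) and alkylated with F3 to give 2-[2,5-bis(benzyloxy)phenyl]-2-(4-{2-(benzyloxy)-5-[(E)-2-(3-methoxyphenyl)ethenyl]phenoxy}benzyl)-1,3-dithiane F4. Excess W-2 Raney nickel under H2 in refluxing EtOH then cleaves both C–S bonds, saturates the stilbene and hydrogenolyses the three aryl benzyl ethers, giving 11.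

Step 2 is the second risk, because the olefination runs on a phenoxide-bearing aldehyde and may stall or give a low yield. The fallback sets out from 4 and comes back at 5 by masking the phenol. Aldehyde 4 is treated with MOMCl and iPr2NEt (CH2Cl2, 0 °C → rt) to give 4-(benzyloxy)-3-(methoxymethoxy)benzaldehyde F5. Horner–Wadsworth–Emmons reaction of F5 with 3 (NaH, THF, 0 °C → rt) gives 1-(benzyloxy)-2-(methoxymethoxy)-4-[(E)-2-(3-methoxyphenyl)ethenyl]benzene F6. HCl in MeOH at 50 °C removes the MOM group and delivers 5.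

Step 5 is the third risk. Residual Ru or phosphine from step 4 can poison Pd, one hindered benzyl ether may survive, and the hydroquinone product is air-sensitive. The fallback sets out from 10 and comes back at 11 in two metal-free stages. Diimide (TsNHNH2, NaOAc, THF/H2O, reflux) saturates both C=C bonds to give 1,4-bis(benzyloxy)-2-[2-(4-{2-(benzyloxy)-5-[2-(3-methoxyphenyl)ethyl]phenoxy}phenyl)ethyl]benzene F7. BCl3 with pentamethylbenzene as cation scavenger (CH2Cl2, −78 °C) then removes the three benzyl groups while the aryl methyl ether stays, giving 11.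

**Further compounds**

F1 | step 4 | 2-[2,5-bis(benzyloxy)phenyl]-1,3-dithiane | C1CSC(SC1)c1cc(OCc2ccccc2)ccc1OCc1ccccc1
F2 | step 4 | (4-{2-(benzyloxy)-5-[(E)-2-(3-methoxyphenyl)ethenyl]phenoxy}phenyl)methanol | COc1cccc(/C=C/c2ccc(OCc3ccccc3)c(Oc3ccc(CO)cc3)c2)c1
F3 | step 4 | 1-(benzyloxy)-2-[4-(bromomethyl)phenoxy]-4-[(E)-2-(3-methoxyphenyl)ethenyl]benzene | COc1cccc(/C=C/c2ccc(OCc3ccccc3)c(Oc3ccc(CBr)cc3)c2)c1
F4 | step 4 | 2-[2,5-bis(benzyloxy)phenyl]-2-(4-{2-(benzyloxy)-5-[(E)-2-(3-methoxyphenyl)ethenyl]phenoxy}benzyl)-1,3-dithiane | COc1cccc(/C=C/c2ccc(OCc3ccccc3)c(Oc3ccc(CC4(SCCCS4)c4cc(OCc5ccccc5)ccc4OCc4ccccc4)cc3)c2)c1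
F5 | step 2 | 4-(benzyloxy)-3-(methoxymethoxy)benzaldehyde | COCOc1cc(C=O)ccc1OCc1ccccc1
F6 | step 2 | 1-(benzyloxy)-2-(methoxymethoxy)-4-[(E)-2-(3-methoxyphenyl)ethenyl]benzene | COCOc1cc(/C=C/c2cccc(OC)c2)ccc1OCc1ccccc1
F7 | step 5 | 1,4-bis(benzyloxy)-2-[2-(4-{2-(benzyloxy)-5-[2-(3-methoxyphenyl)ethyl]phenoxy}phenyl)ethyl]benzene | COc1cccc(CCc2ccc(OCc3ccccc3)c(Oc3ccc(CCc4cc(OCc5ccccc5)ccc4OCc4ccccc4)cc3)c2)c1
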